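Whatever the catalyst does, each reagent consumed makes one target or one second product, so in this flask the reagent charge is shared out between those two.

    starting material + free catalyst ⇌ catalyst intermediate A (K1 = 61 M⁻¹, k1 = 12 M⁻¹ s⁻¹)
    reagent + catalyst intermediate A → free catalyst + target (k2 = 34 M⁻¹ s⁻¹)
    second substrate + free catalyst ⇌ catalyst intermediate B (K3 = 5.5 M⁻¹, k3 = 23 M⁻¹ s⁻¹)
    reagent + catalyst intermediate B → free catalyst + second product (k4 = 12 M⁻¹ s⁻¹)
    crystals ⇌ target, rate k5*(cs5 - [target]) while solid is left; crystals form when [target] > cs5 (cs5 = 0.060 M, k5 = 1.3 s⁻¹)

starting material 0.23 M; second substrate 0.500 equiv; reagent 0.700 equiv; free catalyst 2.5 mol% (in portions, 4); time 20 min; the portions of free catalyst follow each other after 6.0 s, the first at the start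

- at 20 min, what has stopped the reaction, if anything has (no working catalyst is left / it is still moving / all of the starting material has reacted / the reagent has run out first / forward and back rates have come level)
- share of the starting material used up at 20 min
- target at 20 min, in percent of the starting material charged
- catalyst intermediate A at 20 min, in percent of the starting material charged
- amount of target if the flask were left three thousand times as long, in percent of the starting material charged

- for target the crystals are counted in
- as a solid, counted per litre of solution: crystals
- the reaction counts as stopped when no species that holds the starting material changes by six tenths of a point or more over the second half of the time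
- run time (flask): 20 min

With 0.700 equiv of reagent, which I take as the limiting reagent, target can reach 70.0%, less what goes to second product. Free catalyst is captured by starting material or second substrate. Each intermediate then goes on with reagent or falls back, at 0.197 s⁻¹ for A and 4.18 s⁻¹ for B. So each has a chance of going on, on-rate over on-rate plus back-rate.

My small table has three rows, by reagent level:

- Full charge: chance A 96.5%, chance B 31.6%, factor 1.59.
- 0.5 of the charge: chance A 93.3%, chance B 18.8%, factor 2.59.
- Reagent nearly nil: factor 31.4.

Read down the columns: chance B falls by a larger ratio than chance A, so the factor climbs as reagent drops. The last row belongs to the tail, when little reagent remains to be split, so I carry the middle row as S, the working selectivity factor: fractional loss of starting material over fractional loss of second substrate.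

Let a and b be the parts of starting material and second substrate not yet turned over. Then d ln a = S d ln b integrates to a = b^S. The balance says that the part of starting material lost, plus 0.500 equiv times the part of second substrate lost, equals 0.700 equiv. Solving the two together gives target 56.3%, with conversion above it by what intermediate A holds, at most 2.50%.

The forecast says the reagent has run out first, with conversion 60%, target 58% (55% to 61%), intermediate A 2% and finally 58%, because “the side route falls away as reagent drops”; its target is higher than mine.

The simulation gives, at 20 min: the reagent has run out first, with 0% of the reagent left, conversion 59.9%, target 57.9%, intermediate A 1.98%, and on long standing target 57.9%.

Read from this flask's target and unbound second substrate, S is 3.09, higher than my middle row. Conversion in this flask stands at 59.9% because of the falling level of reagent, down to 0% of its charge: the same run without that fall reaches 100%. The neighbour flask with 0.200 equiv of second substrate has the same reagent, so I keep my S, and the two equations give 63.6%; that neighbour flask holds target 64.4%.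

Its constants are assumed; the flask was simulated.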